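Ring A is closed last, across C2–C3 (clerodane numbering), by a type 2 intramolecular carbonyl-ene reaction. The step exploits the C18H2=C4–C3–C2–O array of ring A, a 3-methylenecyclohexanol retron next to the quaternary C5: in one operation an acetaldehyde arm on C10 and an isopropenyl group on C5 of a fully substituted ring B give the C2–C3 bond, the C4=C18 exocyclic methylene and the C2 oxygen. The cis arms come from the cyclopentane ring of an (S)-Hajos–Parrish-type enedione, a temporary ring that also directs C10, C9, C8 and C7; allylic oxidation at C3 and diol oxidation then give the diosphenol.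

Key step: step 17

Remark on the chemistry: all atoms carry the clerodane numbers of the target (ring A: C1–C5 and C10; ring B: C5–C10; C17 on C8, C18 on C4, C19 on C5, C20 on C9, side chain C11–C16). In the hydrindane intermediates the five-membered ring is C5–C4–C2–C1–C10. The hydrogenation of step 4 is assumed to give the cis ring fusion, as is usual for angularly methylated hydrindenones. Compounds 24 and 25 are carried as epimer mixtures at C2 (and C3), which converge in step 19.

Step 1
Reactants: 1 2-methylcyclopentane-1,3-dione; 2 pent-1-en-3-one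
Product: 3 2-methyl-2-(3-oxopentyl)cyclopentane-1,3-dione
Conditions: H2O, AcOH (cat.), 70 °C
Reagents that add atoms: none
Why: Michael addition of the enolised 1,3-dione to the enone should give the prochiral triketone, with no stereocentre yet.

Step 2
Reactants: 3 2-methyl-2-(3-oxopentyl)cyclopentane-1,3-dione
Product: 4 (7aS)-4,7a-dimethyl-2,3,7,7a-tetrahydro-1H-indene-1,5(6H)-dione
Conditions: L-phenylalanine (1 equiv), HClO4 (1 M aq, 0.5 equiv), MeCN, reflux; recrystallisation
Reagents that add atoms: none
Why: Hajos–Parrish–Eder–Sauer–Wiechert aldol condensation, in which the enamine of the side-chain ketone with the L-amino acid attacks one of the two enantiotopic ring carbonyls, should set the quaternary C5 as (S) and close ring B as the C9=C10 enone.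

Step 3
Reactants: 4 (7aS)-enedione
Product: 5 (1S,7aS)-1-hydroxy-4,7a-dimethyl-1,2,3,6,7,7a-hexahydro-5H-inden-5-one
Conditions: NaBH4 (0.3 equiv), EtOH, −20 °C
Reagents that add atoms: none
Why: Chemoselective NaBH4 1,2-reduction of the saturated C4 ketone (the conjugated C8 ketone reacts more slowly), with hydride attack anti to the C19 methyl, masks C4 against enolisation during the work on ring B.

Step 4
Reactants: 5 hydroxy enone
Product: 6 cis-fused hydroxy hydrindanone
Conditions: H2 (3 atm), 10% Pd/C, EtOH, rt
Reagents that add atoms: none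
Why: Heterogeneous catalytic hydrogenation adds H2 syn to the tetrasubstituted C9=C10 bond and should set C10–H cis to the C19 methyl (cis-hydrindane); the C9 centre is erased again in step 5.

Step 5
Reactants: 6 cis-fused hydroxy hydrindanone
Product: 7 C8=C9 triethylsilyl enol ether with C4 triethylsilyl ether
Conditions: Et3SiOTf (2.5 equiv), Et3N, CH2Cl2, 0 °C → rt (equilibrating)
Reagents that add atoms: triethylsilyl trifluoromethanesulfonate CC[Si](CC)(CC)OS(=O)(=O)C(F)(F)F
Why: Soft enolisation and O-silylation under equilibrating conditions should give the thermodynamic, tetrasubstituted C8=C9 silyl enol ether and silylate the C4 hydroxyl in the same operation.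

Step 6
Reactants: 7 silyl enol ether; 8 but-3-en-2-one
Product: 9 C9-quaternary diketone
Conditions: TiCl4 (1.1 equiv), CH2Cl2, −78 °C; aq. K2CO3
Reagents that add atoms: none
Why: Mukaiyama–Michael addition builds the C9 quaternary centre, the activated enone approaching the convex face of the cis-hydrindane anti to the C10–C1 bond and away from C4–OSiEt3, which should place the 3-oxobutyl chain cis to C10–H and the C20 methyl trans to it.

Step 7
Reactants: 9 C9-quaternary diketone; 10 tert-butyl 2-(diethoxyphosphoryl)acetate
Product: 11 (E)-enoate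
Conditions: NaH, THF, 0 °C → rt; removal of the minor (Z)-isomer
Reagents that add atoms: none
Why: Horner–Wadsworth–Emmons olefination should occur only at the unhindered methyl ketone (the C8 ketone is flanked by the quaternary C9) and favour the (E)-trisubstituted enoate.

Step 8
Reactants: 11 (E)-enoate
Product: 12 C7=C8 enol triflate
Conditions: Tf2O, 2,6-di-tert-butyl-4-methylpyridine, CH2Cl2, 0 °C → rt
Reagents that add atoms: trifluoromethanesulfonic anhydride O=S(=O)(OS(=O)(=O)C(F)(F)F)C(F)(F)F
Why: Ketone-to-enol-triflate conversion can enolise only toward C7 because C9 is quaternary, and the absence of a strong base leaves the γ-hydrogens of the enoate untouched.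

Step 9
Reactants: 12 C7=C8 enol triflate
Product: 13 C7=C8 alkene with C17 methyl
Conditions: MeZnCl (2 equiv), Pd(PPh3)4 (5 mol%), THF, 50 °C
Reagents that add atoms: methylzinc chloride C[Zn]Cl
Why: Negishi cross-coupling of the alkenyl triflate installs C17 on C8 and tolerates the ester and the silyl ether.

Step 10
Reactants: 13 C7=C8 alkene
Product: 14 C7 alcohol
Conditions: BH3·THF, THF, 0 °C → rt; then H2O2, aq. NaOH, 0 °C
Reagents that add atoms: hydrogen peroxide OO
Why: Hydroboration–oxidation puts boron on the less substituted C7 and adds H and B syn from the face opposite the pseudoaxial C20 methyl and the axial C5–C4 bond, so C7–OH and C8–H should end cis to the side chain and the C17 methyl trans to the hydroxyl (both equatorial).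

Step 11
Reactants: 14 C7 alcohol
Product: 15 C7 acetate
Conditions: Ac2O, pyridine, DMAP (cat.), CH2Cl2, rt
Reagents that add atoms: acetic anhydride CC(=O)OC(C)=O
Why: DMAP-catalysed acylation of the secondary C7 alcohol gives the acetate that is kept to the end.

Step 12
Reactants: 15 C7 acetate
Product: 17 C4 cyclopentanone, via C4 alcohol 16 (not isolated)
Conditions: CrO3, aq. H2SO4, acetone, 0 °C → rt
Reagents that add atoms: none
Why: Jones oxidation cleaves the triethylsilyl ether under the acidic conditions and oxidises the freed secondary alcohol to the cyclopentanone in one operation, while acetate, enoate and tert-butyl ester should survive.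

Step 13
Reactants: 17 C4 cyclopentanone
Product: 18 C4=C2 enol triflate
Conditions: Tf2O, 2,6-di-tert-butyl-4-methylpyridine, CH2Cl2, 0 °C → rt
Reagents that add atoms: trifluoromethanesulfonic anhydride O=S(=O)(OS(=O)(=O)C(F)(F)F)C(F)(F)F
Why: Enol triflate formation as in step 8, where the quaternary C5 allows enolisation only toward C2.

Step 14
Reactants: 18 C4=C2 enol triflate
Product: 19 methylcyclopentene
Conditions: MeZnCl (2 equiv), Pd(PPh3)4 (5 mol%), THF, 50 °C
Reagents that add atoms: methylzinc chloride C[Zn]Cl
Why: Negishi methylation of the cyclopentenyl triflate gives the 1-methylcyclopentene whose methyl carbon becomes C18.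

Step 15
Reactants: 19 methylcyclopentene
Product: 21 keto dimethyl acetal, via keto aldehyde 20 (not isolated)
Conditions: O3 (1 equiv), CH2Cl2–MeOH, −78 °C (Sudan Red 7B end point); Me2S, → rt; then HC(OMe)3, PPTS (cat.), MeOH, rt
Reagents that add atoms: ozone [O-][O+]=O; trimethyl orthoformate COC(OC)OC
Why: Ozonolysis with reductive work-up cleaves the electron-rich trisubstituted cyclopentene far faster than the conjugated enoate, turning the temporary ring into an acetyl group on C5 and a C2 aldehyde arm on C10 held cis, and only the unhindered aldehyde is then acetalised.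

Step 16
Reactants: 21 keto dimethyl acetal
Product: 23 isopropenyl aldehyde, via isopropenyl acetal 22 (not isolated)
Conditions: Cp2Ti(μ-CH2)(μ-Cl)AlMe2 (Tebbe reagent, 1.2 equiv), pyridine (cat.), THF–toluene, −40 → 0 °C; aq. NaOH quench, filtration; then 1 M HCl, THF, rt
Reagents that add atoms: Tebbe reagent C[Al-]1(C)C[Ti]([Cl+]1)(C1C=CC=C1)C1C=CC=C1; water O
Why: Tebbe methylenation (non-basic titanium methylidene, ketone-selective over esters at low temperature) converts the hindered methyl ketone into the isopropenyl group, whose new CH2 becomes C3, and mild aqueous acid then hydrolyses the acetal without touching the alkene or the esters.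

Step 17
Reactants: 23 isopropenyl aldehyde
Product: 24 homoallylic alcohol (ring A closed)
Conditions: Me2AlCl (2.5 equiv), CH2Cl2, −78 → −20 °C
Reagents that add atoms: none
Why: Me2AlCl activates the aldehyde, the terminal CH2 of the isopropenyl group (C3) attacks the carbonyl carbon C2 and a hydrogen of the isopropenyl methyl (C18) passes to oxygen, so the C2–C3 bond, the C4=C18 exocyclic alkene and the C2 hydroxyl arise together (concerted, or through a tight C4 cation that is deprotonated at once). The closest known reaction type is the Lewis-acid-promoted type 2 intramolecular carbonyl-ene cyclisation of δ,ε-unsaturated aldehydes to 3-methylenecyclohexanols. Ring A closes as a six-membered ring, 6-exo-trig at the aldehyde with both ene carbons (C3, C4) inside the ring, through a chair-like transition state that the cis C5/C10 arms make possible. The only new stereocentre, C2, is set by that chair (oxygen probably equatorial) but is not needed, since both epimers converge on the C2 enol in step 19. The step needs regioselective hydrogen transfer and chemoselectivity: C5 is quaternary, so only the methyl group can deliver hydrogen and no endocyclic alkene isomer can form, the electron-poor enoate is no ene partner, and Me2AlCl scavenges protons that would start Prins-type side reactions.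

Step 18
Reactants: 24 homoallylic alcohol
Product: 25 C2,C3-diol
Conditions: SeO2 (0.5 equiv), t-BuOOH (3 equiv), CH2Cl2, rt
Reagents that add atoms: selenium dioxide O=[Se]=O; tert-butyl hydroperoxide CC(C)(C)OO
Why: SeO2 allylic oxidation (ene reaction at C18, then [2,3]-sigmatropic shift) returns the exocyclic C4=C18 bond and hydroxylates C3, the only allylic carbon with hydrogen because C5 is quaternary, while the electron-poor enoate should be inert and the C3 configuration is irrelevant.

Step 19
Reactants: 25 C2,C3-diol
Product: 26 diosphenol tert-butyl ester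
Conditions: IBX (3 equiv), DMSO, rt
Reagents that add atoms: none
Why: IBX oxidation takes the 1,2-diol to the 1,2-diketone without C–C cleavage, and the C2 carbonyl enolises toward C1 (C4 has no hydrogen), which should deliver the diosphenol conjugated with the C3 ketone under base-free conditions that leave C10 untouched.

Step 20
Reactants: 26 diosphenol tert-butyl ester
Product: 27 CNP0192653.1
Conditions: CF3CO2H, CH2Cl2, 0 °C → rt
Reagents that add atoms: none
Why: Acidolysis of the tert-butyl ester (loss of isobutene) frees the carboxylic acid while the acetate, the diosphenol and the alkenes should be stable.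

Compound list

1 | 2-methylcyclopentane-1,3-dione | CC1C(=O)CCC1=O | starting material
2 | pent-1-en-3-one (ethyl vinyl ketone) | C=CC(=O)CC | starting material
3 | 2-methyl-2-(3-oxopentyl)cyclopentane-1,3-dione | CCC(=O)CCC1(C)C(=O)CCC1=O | intermediate
4 | (7aS)-4,7a-dimethyl-2,3,7,7a-tetrahydro-1H-indene-1,5(6H)-dione | C[C@]12CCC(=O)C(C)=C1CCC2=O | intermediate
5 | (1S,7aS)-1-hydroxy-4,7a-dimethyl-1,2,3,6,7,7a-hexahydro-5H-inden-5-one (C4 hydroxyl cis to the C19 methyl) | O[C@H]1CCC2=C(C)C(=O)CC[C@]12C | intermediate
6 | cis-fused 1-hydroxy-4,7a-dimethyloctahydro-5H-inden-5-one: C10–H cis to the C19 methyl, C9–H cis to C10–H, hydroxyl cis to C19 | O[C@H]1CC[C@@H]2[C@H](C)C(=O)CC[C@]12C | intermediate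
7 | bis-silyl derivative of 6: C8=C9 triethylsilyl enol ether and C4 triethylsilyl ether | CC[Si](CC)(CC)O[C@H]1CC[C@@H]2C(C)=C(O[Si](CC)(CC)CC)CC[C@]12C | intermediate
8 | but-3-en-2-one (methyl vinyl ketone) | C=CC(C)=O | starting material
9 | C9-quaternary diketone: C8 ketone, C9 bearing the C20 methyl and a 3-oxobutyl chain (chain cis to C10–H and C19), C4 triethylsilyl ether | CC[Si](CC)(CC)O[C@H]1CC[C@@H]2[C@@](C)(CCC(C)=O)C(=O)CC[C@]12C | intermediate
10 | tert-butyl 2-(diethoxyphosphoryl)acetate | CCOP(=O)(CC(=O)OC(C)(C)C)OCC | starting material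
11 | (E)-enoate: tert-butyl (2E)-3-methylpent-2-enoate chain on C9, C8 ketone, C4 triethylsilyl ether | CC[Si](CC)(CC)O[C@H]1CC[C@@H]2[C@@](C)(CC/C(C)=C/C(=O)OC(C)(C)C)C(=O)CC[C@]12C | intermediate
12 | C7=C8 enol triflate of 11 | CC[Si](CC)(CC)O[C@H]1CC[C@@H]2[C@@](C)(CC/C(C)=C/C(=O)OC(C)(C)C)C(OS(=O)(=O)C(F)(F)F)=CC[C@]12C | intermediate
13 | C7=C8 alkene carrying the C17 methyl on C8 | CC[Si](CC)(CC)O[C@H]1CC[C@@H]2[C@@](C)(CC/C(C)=C/C(=O)OC(C)(C)C)C(C)=CC[C@]12C | intermediate
14 | C7 alcohol: C7–OH and C8–H cis to the side chain, C17 methyl trans to the hydroxyl | CC[Si](CC)(CC)O[C@H]1CC[C@@H]2[C@@](C)(CC/C(C)=C/C(=O)OC(C)(C)C)[C@H](C)[C@@H](O)C[C@]12C | intermediate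
15 | C7 acetate of 14 | CC[Si](CC)(CC)O[C@H]1CC[C@@H]2[C@@](C)(CC/C(C)=C/C(=O)OC(C)(C)C)[C@H](C)[C@@H](OC(C)=O)C[C@]12C | intermediate
16 | C4 alcohol (silyl ether of 15 cleaved; not isolated) | O[C@H]1CC[C@@H]2[C@@](C)(CC/C(C)=C/C(=O)OC(C)(C)C)[C@H](C)[C@@H](OC(C)=O)C[C@]12C | intermediate
17 | C4 cyclopentanone with C7 acetate | O=C1CC[C@@H]2[C@@](C)(CC/C(C)=C/C(=O)OC(C)(C)C)[C@H](C)[C@@H](OC(C)=O)C[C@]12C | intermediate
18 | C4=C2 enol triflate of 17 | O=S(=O)(OC1=CC[C@@H]2[C@@](C)(CC/C(C)=C/C(=O)OC(C)(C)C)[C@H](C)[C@@H](OC(C)=O)C[C@]12C)C(F)(F)F | intermediate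
19 | methylcyclopentene: C4=C2 double bond, methyl (future C18) on C4 | CC1=CC[C@@H]2[C@@](C)(CC/C(C)=C/C(=O)OC(C)(C)C)[C@H](C)[C@@H](OC(C)=O)C[C@]12C | intermediate
20 | keto aldehyde: ring B with acetyl (C4 and future C18) and C19 methyl on C5 and a 2-oxoethyl arm (C1, C2) on C10, arms cis (not isolated) | O=CC[C@@H]1[C@@](C)(CC/C(C)=C/C(=O)OC(C)(C)C)[C@H](C)[C@@H](OC(C)=O)C[C@]1(C)C(C)=O | intermediate
21 | keto dimethyl acetal of 20 | COC(OC)C[C@@H]1[C@@](C)(CC/C(C)=C/C(=O)OC(C)(C)C)[C@H](C)[C@@H](OC(C)=O)C[C@]1(C)C(C)=O | intermediate
22 | isopropenyl dimethyl acetal (not isolated) | COC(OC)C[C@@H]1[C@@](C)(CC/C(C)=C/C(=O)OC(C)(C)C)[C@H](C)[C@@H](OC(C)=O)C[C@]1(C)C(C)=C | intermediate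
23 | isopropenyl aldehyde: isopropenyl and C19 methyl on C5, 2-oxoethyl arm on C10, arms cis | O=CC[C@@H]1[C@@](C)(CC/C(C)=C/C(=O)OC(C)(C)C)[C@H](C)[C@@H](OC(C)=O)C[C@]1(C)C(C)=C | intermediate
24 | homoallylic alcohol: cis-decalin with C4=C18 exocyclic methylene and C2 hydroxyl (both C2 epimers) | C=C1CC(O)C[C@@H]2[C@@](C)(CC/C(C)=C/C(=O)OC(C)(C)C)[C@H](C)[C@@H](OC(C)=O)C[C@]12C | intermediate
25 | C2,C3-diol with C4=C18 methylene (diastereomer mixture at C2 and C3) | C=C1C(O)C(O)C[C@@H]2[C@@](C)(CC/C(C)=C/C(=O)OC(C)(C)C)[C@H](C)[C@@H](OC(C)=O)C[C@]12C | intermediate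
26 | diosphenol tert-butyl ester (tert-butyl ester of the target) | C=C1C(=O)C(O)=C[C@@H]2[C@@](C)(CC/C(C)=C/C(=O)OC(C)(C)C)[C@H](C)[C@@H](OC(C)=O)C[C@]12C | intermediate
27 | CNP0192653.1: 7-acetoxy-2-hydroxy-3-oxo-5,10-cis-cleroda-1,4(18),13E-trien-15-oic acid | C=C1C(=O)C(O)=C[C@@H]2[C@@](C)(CC/C(C)=C/C(=O)O)[C@H](C)[C@@H](OC(C)=O)C[C@]12C | target

Total step count: 20. Longest linear sequence: 20 steps (from 1).

Steps most likely to fail

1. Step 17 (ring closure). The Lewis acid may ionise the substrate to a free tertiary C4 cation, which leads to chloride capture or alkene isomerisation, or the aldehyde may condense intermolecularly. Fallback, aldol then methylenation: it sets out from 20, isolated by leaving out the acetalisation of step 15. A proline-catalysed intramolecular aldol addition (L-proline, DMSO, rt; 6-enolexo) forms the same C2–C3 bond and should give the β-hydroxy ketone F1, ring A with a C4 ketone and a C2 hydroxyl. The acetyl group can enolise only at its methyl carbon, which here becomes C3, and the aldehyde enol cannot cyclise because it would form a four-membered ring. Tebbe methylenation of the C4 ketone with excess reagent then gives 24, where the route is rejoined.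

2. Step 18 (allylic oxidation). Oxidation may run on past the allylic alcohol, selenium may attack the allylic positions of the side chain, or material may be lost as organoselenium by-products. Fallback, Rubottom route: it sets out from 24. Dess–Martin oxidation of the C2 alcohol should give the β,γ-unsaturated ketone F2. Soft enolisation toward the doubly activated C3 (TBSOTf, Et3N) should give the 2-silyloxy-1,3-diene F3. Epoxidation of the electron-rich enol ether bond with dimethyldioxirane, followed by mildly acidic work-up, should give the acyloin F4 (C2 ketone, C3 hydroxyl). IBX oxidation of F4 and enolisation toward C1 give 26, where the route is rejoined.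

3. Step 6 (C9 quaternary centre). The enone may polymerise, the Lewis acid may desilylate the hindered enol ether before the C–C bond forms, or face selectivity at C9 may be too low. Fallback, anionic Michael addition to an α-silyl enone: it sets out from 7. MeLi (THF, 0 °C) cleaves the silyl enol ether to the regiodefined lithium enolate, which adds at −78 °C to 3-(triethylsilyl)but-3-en-2-one; the α-silyl group stops polymerisation and proton transfer, and the adduct is the α-silyl ketone F5. NaOMe in MeOH at 0 °C removes the C-silyl group and gives 9, where the route is rejoined.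

Further compounds
F1 | step 17 | β-hydroxy ketone: ring A closed with C4 ketone and C2 hydroxyl | O=C1CC(O)C[C@@H]2[C@@](C)(CC/C(C)=C/C(=O)OC(C)(C)C)[C@H](C)[C@@H](OC(C)=O)C[C@]12C
F2 | step 18 | β,γ-unsaturated ketone: C2 ketone with C4=C18 methylene | C=C1CC(=O)C[C@@H]2[C@@](C)(CC/C(C)=C/C(=O)OC(C)(C)C)[C@H](C)[C@@H](OC(C)=O)C[C@]12C
F3 | step 18 | 2-(tert-butyldimethylsilyloxy)-1,3-diene: C2=C3 silyl enol ether conjugated with C4=C18 | C=C1C=C(O[Si](C)(C)C(C)(C)C)C[C@@H]2[C@@](C)(CC/C(C)=C/C(=O)OC(C)(C)C)[C@H](C)[C@@H](OC(C)=O)C[C@]12C
F4 | step 18 | acyloin: C2 ketone, C3 hydroxyl, C4=C18 methylene | C=C1C(O)C(=O)C[C@@H]2[C@@](C)(CC/C(C)=C/C(=O)OC(C)(C)C)[C@H](C)[C@@H](OC(C)=O)C[C@]12C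
F5 | step 6 | α-silyl ketone Michael adduct: 3-oxo-2-(triethylsilyl)butyl chain on C9 | CC[Si](CC)(CC)O[C@H]1CC[C@@H]2[C@@](C)(CC(C(C)=O)[Si](CC)(CC)CC)C(=O)CC[C@]12C
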